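The oxolane is cut at C2–C3. C2 is a benzylic ether carbon that carries one hydrogen, and C3 bears a one-carbon arm that can stand at the ester level. A rhodium carbenoid placed on C3 (from an α-diazo ester) can therefore insert into the C–H bond of an aryl–CH2–O ether: one operation closes the ring, forms C2–C3 and sets C2 and C3. The precursor is an acyclic methyl 2-diazobutanoate whose C4/C5 pair (silyloxymethyl arm; aryl carbinol ether) comes from an auxiliary-controlled syn aldol. The C5 aryl is deactivated as a pivalate and the ring of the benzyl ether carries a silyl ether, so hydride and fluoride finish the synthesis.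

Key step: step 13

Remark: ring atoms are numbered O1, C2 (aryl carbon derived from the benzyl ether CH2), C3 (carbenoid carbon), C4 and C5 (aldol carbinol carbon); the target is 2,3-cis, 3,4-trans, 4,5-trans, i.e. (2S,3S,4S,5R) in this numbering, which corresponds to (3S,4R) in precursor 19 and (2S,3R,4S,5R) in insertion product 20 (C3 changes letter only because the ester outranks C2).

Step 1
Reactants: 1 syringaldehyde
Product: 2 4-formyl-2,6-dimethoxyphenyl pivalate
Conditions: PivCl, Et3N, DMAP (cat.), CH2Cl2, 0 °C → rt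
Reagents that add atoms: pivaloyl chloride, CC(C)(C)C(=O)Cl
Why: DMAP-catalysed O-acylation of the phenol gives a hindered aryl pivalate that lowers the electron density of this ring and is later cleaved by hydride.

Step 2
Reactants: 1 syringaldehyde
Product: 3 3,5-dimethoxy-4-(triisopropylsilyloxy)benzaldehyde
Conditions: TIPSCl, imidazole, DMF, rt
Reagents that add atoms: chlorotriisopropylsilane, CC(C)[Si](Cl)(C(C)C)C(C)C
Why: Imidazole-promoted silylation of the phenol gives a bulky aryl silyl ether that keeps this ring electron-rich and is removed by fluoride together with the alkyl silyl ether in the last step.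

Step 3
Reactants: 3 silyl-protected aldehyde
Product: 4 [3,5-dimethoxy-4-(triisopropylsilyloxy)phenyl]methanol
Conditions: NaBH4, MeOH, 0 °C
Reagents that add atoms: none
Why: Borohydride reduction of the aryl aldehyde to the benzylic alcohol leaves the aryl silyl ether untouched.

Step 4
Reactants: 4 benzylic alcohol
Product: 5 3,5-dimethoxy-4-(triisopropylsilyloxy)benzyl 2,2,2-trichloroacetimidate
Conditions: Cl3CCN, DBU (10 mol %), CH2Cl2, 0 °C; filtered through basic alumina and used at once
Reagents that add atoms: trichloroacetonitrile, N#CC(Cl)(Cl)Cl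
Why: Base-catalysed addition of the alkoxide to the nitrile (imidate formation) turns the alcohol into a benzyl donor that is activated by acid only.

Step 5
Reactants: 6 (R)-4-benzyloxazolidin-2-one; 7 pent-4-enoyl chloride
Product: 8 (R)-4-benzyl-3-(pent-4-enoyl)oxazolidin-2-one
Conditions: n-BuLi, THF, −78 °C; then 7, −78 → 0 °C
Reagents that add atoms: none
Why: N-Acylation of the lithiated oxazolidinone installs a pentenoyl unit whose alkene is a latent ester, so that no γ-hydroxy ester able to lactonise exists before the C5 ether is in place.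

Step 6
Reactants: 8 pentenoyl imide; 2 aryl aldehyde pivalate
Product: 10 (4R)-4-benzyl-3-[(2R)-2-{(R)-[3,5-dimethoxy-4-(pivaloyloxy)phenyl](hydroxy)methyl}pent-4-enoyl]oxazolidin-2-one, via Z-dibutylboron enolate 9 (not isolated)
Conditions: Bu2BOTf, i-Pr2NEt, CH2Cl2, −78 → 0 °C; 2, −78 → 0 °C; then pH 7 buffer, MeOH, 30% H2O2, 0 °C
Reagents that add atoms: none
Why: Evans syn-aldol in which the Z-boron enolate reacts through a closed chair transition state with the auxiliary carbonyl turned away and its (R)-benzyl group shielding one enolate face, which sets C4 and C5 as the syn pair that becomes 4,5-trans in the ring.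

Step 7
Reactants: 10 syn-aldol adduct; 5 benzyl trichloroacetimidate
Product: 11 (4R)-4-benzyl-3-[(2R)-2-{(R)-[3,5-dimethoxy-4-(pivaloyloxy)phenyl]{[3,5-dimethoxy-4-(triisopropylsilyloxy)phenyl]methoxy}methyl}pent-4-enoyl]oxazolidin-2-one
Conditions: 5 (2 equiv, slow addition), TfOH (1 mol %), CH2Cl2, 4 Å MS, −40 → −10 °C
Reagents that add atoms: none
Why: Acid-catalysed O-benzylation by the trichloroacetimidate forms the ether whose CH2 becomes C2 under conditions that cannot cause retro-aldol cleavage, while C5 keeps its configuration because its own ionisation is disfavoured by the acyloxy-substituted ring.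

Step 8
Reactants: 11 ether imide
Product: 12 4-[(1R,2S)-1-{[3,5-dimethoxy-4-(triisopropylsilyloxy)phenyl]methoxy}-2-(hydroxymethyl)pent-4-en-1-yl]-2,6-dimethoxyphenyl pivalate
Conditions: LiBH4, MeOH (1.5 equiv), THF, 0 °C
Reagents that add atoms: none
Why: Reductive cleavage of the N-acyl oxazolidinone by hydride attack on the exocyclic carbonyl releases the C4 hydroxymethyl arm, the di-ortho-substituted aryl pivalate being much less electrophilic than the imide at 0 °C.

Step 9
Reactants: 12 primary alcohol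
Product: 13 4-[(1R,2S)-2-{[tert-butyl(dimethyl)silyl]oxymethyl}-1-{[3,5-dimethoxy-4-(triisopropylsilyloxy)phenyl]methoxy}pent-4-en-1-yl]-2,6-dimethoxyphenyl pivalate
Conditions: TBSCl, imidazole, CH2Cl2, rt
Reagents that add atoms: tert-butyl(chloro)dimethylsilane, CC(C)(C)[Si](C)(C)Cl
Why: Imidazole-promoted silylation masks the C4 arm as an ether that is inert to strong base and offers the carbenoid no C–H bond within reach.

Step 10
Reactants: 13 silyl ether alkene
Product: 15 4-[(1R,2S)-2-{[tert-butyl(dimethyl)silyl]oxymethyl}-1-{[3,5-dimethoxy-4-(triisopropylsilyloxy)phenyl]methoxy}-4-oxobutyl]-2,6-dimethoxyphenyl pivalate, via vicinal diol 14 (not isolated)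
Conditions: K2OsO4·2H2O (2 mol %), NaIO4 (4 equiv), 2,6-lutidine, dioxane/H2O (3:1), rt
Reagents that add atoms: sodium periodate, [Na+].[O-]I(=O)(=O)=O (oxygen of the new C=O, relayed by osmium tetroxide)
Why: Lemieux–Johnson cleavage (osmium-catalysed dihydroxylation of the terminal alkene, then periodate scission) gives the aldehyde without touching the electron-rich rings or the benzylic ether.

Step 11
Reactants: 15 aldehyde
Product: 17 methyl (3S,4R)-3-{[tert-butyl(dimethyl)silyl]oxymethyl}-4-{[3,5-dimethoxy-4-(triisopropylsilyloxy)phenyl]methoxy}-4-[3,5-dimethoxy-4-(pivaloyloxy)phenyl]butanoate, via carboxylic acid 16 (not isolated)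
Conditions: NaClO2, NaH2PO4, 2-methylbut-2-ene, t-BuOH/H2O, 0 °C → rt; then crude 16, TMSCHN2, PhMe/MeOH (4:1), 0 °C
Reagents that add atoms: sodium chlorite, [Na+].[O-]Cl=O; trimethylsilyldiazomethane, C[Si](C)(C)C=[N+]=[N-]
Why: Pinnick oxidation with a hypochlorite scavenger, followed by O-methylation of the crude acid with trimethylsilyldiazomethane, gives the methyl ester under conditions too mild to disturb the silyl ethers or the pivalate.

Step 12
Reactants: 17 methyl ester
Product: 19 methyl (3S,4R)-3-{[tert-butyl(dimethyl)silyl]oxymethyl}-2-diazo-4-{[3,5-dimethoxy-4-(triisopropylsilyloxy)phenyl]methoxy}-4-[3,5-dimethoxy-4-(pivaloyloxy)phenyl]butanoate, via α-formyl ester 18 (not isolated)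
Conditions: LDA (1.3 equiv), THF, −78 °C; HCO2CH2CF3, −78 → 0 °C; aq NH4Cl; then crude 18, p-ABSA, Et3N, MeCN, 0 °C → rt
Reagents that add atoms: 4-acetamidobenzenesulfonyl azide, CC(=O)Nc1ccc(cc1)S(=O)(=O)N=[N+]=[N-]
Why: Claisen-type C-formylation of the lithium ester enolate followed by Regitz deformylative diazo transfer places the diazo group on C3; C4 carries no leaving group, so the enolate cannot eliminate, and neither stereocentre is touched.

Step 13
Reactants: 19 α-diazo ester
Product: 20 methyl (2S,3R,4S,5R)-4-{[tert-butyl(dimethyl)silyl]oxymethyl}-2-[3,5-dimethoxy-4-(triisopropylsilyloxy)phenyl]-5-[3,5-dimethoxy-4-(pivaloyloxy)phenyl]oxolane-3-carboxylate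
Conditions: dirhodium tetrakis(N-phthaloyl-tert-leucinate), Rh2(PTTL)4 (1 mol %, matched enantiomer), CH2Cl2, −78 → −40 °C, slow addition of 19
Reagents that add atoms: none
Why: The dirhodium tetracarboxylate expels N2 from 19 to give an electrophilic rhodium carbenoid at C3, which draws the hydride-like C2–H bond of the benzylic ether into a concerted, asynchronous three-centre transition state that forms C2–C3 and C3–H and releases the catalyst. The closest known reaction type is the dirhodium-catalysed intramolecular 1,5 C–H insertion of α-diazo esters and α-diazo lactones next to ether oxygen, ArCH2–O bonds included, which gives cis-2-aryl cyclic ether 3-carboxylates. The oxolane closes by 1,5-insertion, a five-membered ring formed through a chair-like six-centre array of C3, C4, C5, O1, C2 and the migrating hydrogen. C2 is set by that chair, in which the new aryl group sits pseudo-equatorial like the C5 aryl and the C4 arm, hence 2,5-cis; C3 is set by the approach of the C–H bond with the aryl group turned away from the carboxylate wall and towards the ester, which places the ester cis to the C2 aryl and trans to the C4 arm, and the chiral ligand sphere is expected to reinforce this sense. Insertion must outrun the 1,2-hydride shift from C4, attack on the C5 aryl ring and reaction at other C–H bonds: the C2–H bond is the only one activated at once by oxygen, by an electron-rich aryl group and by 1,5 geometry, the bulky phthalimido carboxylate at −78 °C disfavours hydride migration, the pivalate lowers the nucleophilicity of the C5 ring, and the silyl ethers offer no C–H bond in reach.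

Step 14
Reactants: 20 oxolane ester
Product: 21 {(2S,3S,4S,5R)-4-{[tert-butyl(dimethyl)silyl]oxymethyl}-2-[3,5-dimethoxy-4-(triisopropylsilyloxy)phenyl]-5-(4-hydroxy-3,5-dimethoxyphenyl)oxolan-3-yl}methanol
Conditions: LiAlH4, THF, −20 → 0 °C; Rochelle salt work-up
Reagents that add atoms: none
Why: Lithium aluminium hydride reduces the C3 ester to the second hydroxymethyl group faster than the ester can enolise, so C3 is not epimerised and no retro-oxa-Michael ring opening occurs, and it cleaves the aryl pivalate in the same operation.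

Step 15
Reactants: 21 silyl-protected oxolane diol
Product: 22 [(2S,3S,4S,5R)-2,5-bis(4-hydroxy-3,5-dimethoxyphenyl)oxolane-3,4-diyl]dimethanol (target)
Conditions: TBAF (3 equiv), AcOH (3 equiv), THF, 0 °C → rt
Reagents that add atoms: none
Why: Fluoride-mediated desilylation, buffered with acetic acid so that the freed p-hydroxybenzylic ring ethers meet no strong base, removes the alkyl and the aryl silyl ether together and should give the target.

Compound list
1 | syringaldehyde (4-hydroxy-3,5-dimethoxybenzaldehyde) | COc1cc(C=O)cc(OC)c1O | starting material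
2 | 4-formyl-2,6-dimethoxyphenyl pivalate | COc1cc(C=O)cc(OC)c1OC(=O)C(C)(C)C | intermediate
3 | 3,5-dimethoxy-4-(triisopropylsilyloxy)benzaldehyde | COc1cc(C=O)cc(OC)c1O[Si](C(C)C)(C(C)C)C(C)C | intermediate
4 | [3,5-dimethoxy-4-(triisopropylsilyloxy)phenyl]methanol | COc1cc(CO)cc(OC)c1O[Si](C(C)C)(C(C)C)C(C)C | intermediate
5 | 3,5-dimethoxy-4-(triisopropylsilyloxy)benzyl 2,2,2-trichloroacetimidate | COc1cc(COC(=N)C(Cl)(Cl)Cl)cc(OC)c1O[Si](C(C)C)(C(C)C)C(C)C | intermediate
6 | (R)-4-benzyloxazolidin-2-one | O=C1OC[C@@H](Cc2ccccc2)N1 | starting material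
7 | pent-4-enoyl chloride | C=CCCC(=O)Cl | starting material
8 | (R)-4-benzyl-3-(pent-4-enoyl)oxazolidin-2-one | O=C1OC[C@@H](Cc2ccccc2)N1C(=O)CCC=C | intermediate
9 | (4R)-4-benzyl-3-[(1Z)-1-(dibutylboranyloxy)penta-1,4-dien-1-yl]oxazolidin-2-one (Z-boron enolate) | CCCCB(CCCC)O/C(=C\CC=C)N1C(=O)OC[C@H]1Cc1ccccc1 | intermediate (not isolated)
10 | (4R)-4-benzyl-3-[(2R)-2-{(R)-[3,5-dimethoxy-4-(pivaloyloxy)phenyl](hydroxy)methyl}pent-4-enoyl]oxazolidin-2-one | O=C1OC[C@@H](Cc2ccccc2)N1C(=O)[C@H](CC=C)[C@@H](O)c1cc(OC)c(OC(=O)C(C)(C)C)c(OC)c1 | intermediate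
11 | (4R)-4-benzyl-3-[(2R)-2-{(R)-[3,5-dimethoxy-4-(pivaloyloxy)phenyl]{[3,5-dimethoxy-4-(triisopropylsilyloxy)phenyl]methoxy}methyl}pent-4-enoyl]oxazolidin-2-one | O=C1OC[C@@H](Cc2ccccc2)N1C(=O)[C@H](CC=C)[C@@H](OCc1cc(OC)c(O[Si](C(C)C)(C(C)C)C(C)C)c(OC)c1)c1cc(OC)c(OC(=O)C(C)(C)C)c(OC)c1 | intermediate
12 | 4-[(1R,2S)-1-{[3,5-dimethoxy-4-(triisopropylsilyloxy)phenyl]methoxy}-2-(hydroxymethyl)pent-4-en-1-yl]-2,6-dimethoxyphenyl pivalate | OC[C@H](CC=C)[C@@H](OCc1cc(OC)c(O[Si](C(C)C)(C(C)C)C(C)C)c(OC)c1)c1cc(OC)c(OC(=O)C(C)(C)C)c(OC)c1 | intermediate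
13 | 4-[(1R,2S)-2-{[tert-butyl(dimethyl)silyl]oxymethyl}-1-{[3,5-dimethoxy-4-(triisopropylsilyloxy)phenyl]methoxy}pent-4-en-1-yl]-2,6-dimethoxyphenyl pivalate | CC(C)(C)[Si](C)(C)OC[C@H](CC=C)[C@@H](OCc1cc(OC)c(O[Si](C(C)C)(C(C)C)C(C)C)c(OC)c1)c1cc(OC)c(OC(=O)C(C)(C)C)c(OC)c1 | intermediate
14 | 4,5-dihydroxypentyl analogue of 13 (vicinal diol, both epimers at the new carbinol) | CC(C)(C)[Si](C)(C)OC[C@H](CC(O)CO)[C@@H](OCc1cc(OC)c(O[Si](C(C)C)(C(C)C)C(C)C)c(OC)c1)c1cc(OC)c(OC(=O)C(C)(C)C)c(OC)c1 | intermediate (not isolated)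
15 | 4-[(1R,2S)-2-{[tert-butyl(dimethyl)silyl]oxymethyl}-1-{[3,5-dimethoxy-4-(triisopropylsilyloxy)phenyl]methoxy}-4-oxobutyl]-2,6-dimethoxyphenyl pivalate | CC(C)(C)[Si](C)(C)OC[C@H](CC=O)[C@@H](OCc1cc(OC)c(O[Si](C(C)C)(C(C)C)C(C)C)c(OC)c1)c1cc(OC)c(OC(=O)C(C)(C)C)c(OC)c1 | intermediate
16 | (3S,4R)-3-{[tert-butyl(dimethyl)silyl]oxymethyl}-4-{[3,5-dimethoxy-4-(triisopropylsilyloxy)phenyl]methoxy}-4-[3,5-dimethoxy-4-(pivaloyloxy)phenyl]butanoic acid | CC(C)(C)[Si](C)(C)OC[C@H](CC(=O)O)[C@@H](OCc1cc(OC)c(O[Si](C(C)C)(C(C)C)C(C)C)c(OC)c1)c1cc(OC)c(OC(=O)C(C)(C)C)c(OC)c1 | intermediate (not isolated)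
17 | methyl (3S,4R)-3-{[tert-butyl(dimethyl)silyl]oxymethyl}-4-{[3,5-dimethoxy-4-(triisopropylsilyloxy)phenyl]methoxy}-4-[3,5-dimethoxy-4-(pivaloyloxy)phenyl]butanoate | COC(=O)C[C@@H](CO[Si](C)(C)C(C)(C)C)[C@@H](OCc1cc(OC)c(O[Si](C(C)C)(C(C)C)C(C)C)c(OC)c1)c1cc(OC)c(OC(=O)C(C)(C)C)c(OC)c1 | intermediate
18 | 2-formyl derivative of 17 (α-formyl ester, C2 epimers and enol form) | COC(=O)C(C=O)[C@@H](CO[Si](C)(C)C(C)(C)C)[C@@H](OCc1cc(OC)c(O[Si](C(C)C)(C(C)C)C(C)C)c(OC)c1)c1cc(OC)c(OC(=O)C(C)(C)C)c(OC)c1 | intermediate (not isolated)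
19 | methyl (3S,4R)-3-{[tert-butyl(dimethyl)silyl]oxymethyl}-2-diazo-4-{[3,5-dimethoxy-4-(triisopropylsilyloxy)phenyl]methoxy}-4-[3,5-dimethoxy-4-(pivaloyloxy)phenyl]butanoate | COC(=O)C(=[N+]=[N-])[C@@H](CO[Si](C)(C)C(C)(C)C)[C@@H](OCc1cc(OC)c(O[Si](C(C)C)(C(C)C)C(C)C)c(OC)c1)c1cc(OC)c(OC(=O)C(C)(C)C)c(OC)c1 | intermediate
20 | methyl (2S,3R,4S,5R)-4-{[tert-butyl(dimethyl)silyl]oxymethyl}-2-[3,5-dimethoxy-4-(triisopropylsilyloxy)phenyl]-5-[3,5-dimethoxy-4-(pivaloyloxy)phenyl]oxolane-3-carboxylate | COc1cc([C@H]2O[C@@H](c3cc(OC)c(OC(=O)C(C)(C)C)c(OC)c3)[C@H](CO[Si](C)(C)C(C)(C)C)[C@H]2C(=O)OC)cc(OC)c1O[Si](C(C)C)(C(C)C)C(C)C | intermediate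
21 | {(2S,3S,4S,5R)-4-{[tert-butyl(dimethyl)silyl]oxymethyl}-2-[3,5-dimethoxy-4-(triisopropylsilyloxy)phenyl]-5-(4-hydroxy-3,5-dimethoxyphenyl)oxolan-3-yl}methanol | COc1cc([C@H]2O[C@@H](c3cc(OC)c(O)c(OC)c3)[C@H](CO[Si](C)(C)C(C)(C)C)[C@H]2CO)cc(OC)c1O[Si](C(C)C)(C(C)C)C(C)C | intermediate
22 | [(2S,3S,4S,5R)-2,5-bis(4-hydroxy-3,5-dimethoxyphenyl)oxolane-3,4-diyl]dimethanol (2,3-cis, 3,4-trans, 4,5-trans) | COc1cc([C@H]2O[C@@H](c3cc(OC)c(O)c(OC)c3)[C@H](CO)[C@H]2CO)cc(OC)c1O | target

Total steps: 15. Longest linear sequence: 12 (steps 2–4, then 7–15, from syringaldehyde).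

Steps most likely to fail

Step 13 (C–H insertion). The 1,2-hydride shift from C4 to the carbenoid carbon may outrun insertion, or the insertion may deliver the aryl group at C2 or the ester at C3 on the wrong face.

Step 7 (etherification). The electron-rich benzyl cation may be consumed by Friedel–Crafts self-condensation, or the imidate may rearrange to the trichloroacetamide, before the hindered secondary alcohol is alkylated. The fallback forms the same C–O bond by reductive etherification, with no benzyl cation or imidate. It sets out from 10, which is silylated (TMSCl, imidazole, CH2Cl2) to the trimethylsilyl ether of 10, F1. F1 and aldehyde 3 with Et3SiH and TMSOTf (cat.) in CH2Cl2 at −78 °C should form an oxocarbenium ion that the silane reduces, and the route is rejoined at 11.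

Step 12 (diazo installation). C-Formylation of the hindered, β-branched enolate may stay incomplete, or the formyl group may be lost by retro-Claisen cleavage before diazo transfer. The fallback brings in nitrogen by electrophilic azidation and adjusts it afterwards. It sets out from 17: KHMDS (THF, −78 °C), then 2,4,6-triisopropylbenzenesulfonyl azide and an acetic acid quench give the α-azido ester, methyl 2-azido analogue of 17 (C2 epimers, of no consequence), F2. Staudinger reduction (PPh3, THF/H2O) gives the α-amino ester, methyl 2-amino analogue of 17, F3. Diazotisation (isoamyl nitrite, AcOH cat., CHCl3, 60 °C) should then give the diazo ester, and the route is rejoined at 19.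

Further compounds
F1 | step 7 | (4R)-4-benzyl-3-[(2R)-2-{(R)-[3,5-dimethoxy-4-(pivaloyloxy)phenyl](trimethylsilyloxy)methyl}pent-4-enoyl]oxazolidin-2-one | O=C1OC[C@@H](Cc2ccccc2)N1C(=O)[C@H](CC=C)[C@@H](O[Si](C)(C)C)c1cc(OC)c(OC(=O)C(C)(C)C)c(OC)c1
F2 | step 12 | methyl (3S,4R)-2-azido-3-{[tert-butyl(dimethyl)silyl]oxymethyl}-4-{[3,5-dimethoxy-4-(triisopropylsilyloxy)phenyl]methoxy}-4-[3,5-dimethoxy-4-(pivaloyloxy)phenyl]butanoate (C2 epimers) | COC(=O)C(N=[N+]=[N-])[C@@H](CO[Si](C)(C)C(C)(C)C)[C@@H](OCc1cc(OC)c(O[Si](C(C)C)(C(C)C)C(C)C)c(OC)c1)c1cc(OC)c(OC(=O)C(C)(C)C)c(OC)c1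
F3 | step 12 | methyl (3S,4R)-2-amino-3-{[tert-butyl(dimethyl)silyl]oxymethyl}-4-{[3,5-dimethoxy-4-(triisopropylsilyloxy)phenyl]methoxy}-4-[3,5-dimethoxy-4-(pivaloyloxy)phenyl]butanoate (C2 epimers) | COC(=O)C(N)[C@@H](CO[Si](C)(C)C(C)(C)C)[C@@H](OCc1cc(OC)c(O[Si](C(C)C)(C(C)C)C(C)C)c(OC)c1)c1cc(OC)c(OC(=O)C(C)(C)C)c(OC)c1
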